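Atom numbers C1–C6/O7 are those of the target throughout. "Exo" means on the side of the oxygen bridge and "endo" the opposite side. The 8-oxabicyclo[3.2.1]octanes are named with their own systematic locants: the methyl-bearing bridgehead is C5, the chain A carbon C4, the diazo carbon C3 and the carbonyl carbon C2.

## Structural features

The target is a 7-oxabicyclo[2.2.1]heptane, that is, a cyclohexane C1–C6 whose C1 and C4 are tied together by O7. C1 is a methyl-bearing bridgehead, C2 carries chain A (CH2CH2C(CH3)(OH)CH=CH2) exo, C3 is quaternary with an exo methyl group and the endo chain B (CH2CH2CHBrC(CH3)2Cl), and C4 is the second bridgehead, so C1 to C4 are four contiguous stereocentres with the C3 methyl cis to chain A. Two more stereocentres lie in the chains, out of reach of the bicycle: the (S) tertiary allylic carbinol of chain A and the (S) secondary bromide of chain B, which stands next to a tertiary chloride. The fragile groups are the tertiary allylic alcohol (ionisation, allylic transposition), the vicinal bromochloride (bases, reducing metals, halophiles) and the strained tertiary ether; in addition a carbanion on C2, C3, C5 or C6 is β to a C–O7 bond and can open the bridge. The real difficulty is the quaternary C3 between the substituted C2 and the bridgehead C4, together with two remote centres that only reagents can set. The key step uses the fact that the carbocycle C1–C6 is the ring-contracted form of the seven-membered carbocycle of an 8-oxabicyclo[3.2.1]octan-2-one. In that step C4 is shifted onto C3 (bond C3–C4), and the extruded carbonyl carbon stays on C3 as the first carbon of chain B.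

## Logic of the disconnections

**34 back to 28.** 34 is traced to 33, in which the tertiary hydroxyl is silylated, and the C–Cl and C–Br bonds of 33 are cut. Both come from one C–O bond: 33 from 30 (secondary C–O replaced while bromine moves over from the neighbouring carbon, via 31 and 32), 30 from 29 (C–Br made at the tertiary carbon), and 29 from the trisubstituted alkene of 28. The cut is made here because the bromine-bearing centre is too far from the bicycle for substrate control and the dihalide tolerates neither base nor reducing metals, so it must come last. The gain is that a remote C–Br stereocentre becomes a reagent-controlled epoxidation. The demand is a stereospecific bromine shift without ionisation of the allylic C–O bond of chain A, which is why that oxygen is masked from 28 to 33.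

**28 back to 22.** The O–Si bond of 28 leads to 27. The carbinol C–O bond and the vinyl group of 27 are traced through 26 and 25 to the allylic alcohol 24, and the C=C bond of 24 through 23 to the C=O group of 22. The reason is that ligand-controlled epoxidation of an allylic alcohol is the most dependable way to a tertiary allylic carbinol far from any other centre, and the C–O bond formed in 25 is never broken afterwards. The gain is that chain A shrinks to a methyl ketone. The demand is a pure E alkene in 23 and 24, since the geometry decides the carbinol configuration.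

**22 back to 16.** The ketone of 22 is masked again (21). In chain B the C2′–C3′ bond is cut (21 to 20 and a four-carbon alkenyl bromide), then the B–C bond (20 to 19), the vinyl C=C (19 to 18), and the oxidation level is adjusted through 17 to the ester 16. The reason is that C1′ is neopentyl, so bonds cannot be made there by displacement; olefination at C1′ and coupling at C2′ avoid that. The gain is that chain B is reduced to the ester carbon already on C3. The demand is that hydride, ylide and borane chemistry meet no free ketone, hence the ketal is kept until 21.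

**16 back to 14.** The C3–CH3 bond is cut, via 15. With the ester carbon destined to become the endo chain B, the methyl group is the substituent that must enter exo. The gain is that the quaternary centre becomes a tertiary ester. The demand is exo attack cis to chain A and an enolate that is trapped before it can expel O7.

**14 back to 12 (key disconnection).** The C3–C4 bond is cut and the ester carbon is re-inserted between C3 and C4, via 13. This turns the strained 7-oxabicyclo[2.2.1]heptane into the 8-oxabicyclo[3.2.1]octanone 12, which a cycloaddition can deliver with C1, C2 and C4 already set. The demand is that only the bridgehead migrates and that hydrogen shift does not compete. The configuration at C3 of 14 is deliberately left uncontrolled because 15 erases it.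

**12 back to 6 and 7.** The C=N2 group is removed (12 to 10, via 11). The C–S bond is put back (10 to 9), and the C2–chain A bond is cut (9 to 6 and 8, the latter from 7). Sulfur is taken out before the diazo group is put in, so that 12 holds no second chromophore and no carbene trap, and it is taken out by hydrogenolysis, not through a carbanion that would open the bridge. The gain is an enone whose β-carbon is the future C2. The demand is addition on the face syn to the oxygen bridge in the presence of a sulfoxide.

**6 back to 3 and 4.** The two C–C bonds that join the two-carbon bridge to the bridgeheads are cut, giving the ylide 5 (from 3) and 4. 4 supplies C5 and C6 of the target and the absolute configuration, and its sulfur makes every unwanted isomer a separable diastereomer. The demand is a usable facial preference and enough reactivity to outrun dimerisation of 5.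

**3 back to 1.** The acetate C–O bond leads to 2, and 2 comes from 1 by oxidative ring expansion of the furan. The gain is a bought furan that already holds the C1 methyl group and all six atoms of the five-atom cycloaddition partner.

## Other disconnections considered

**Alternative 1:** The cut is at C3–C1′ (chain B) and at C2–Ca (first carbon of chain A) of a monocyclic ketone; the oxygen bridge is left for later.
- Forward key step: a homoprenyl copper reagent, made from the Grignard reagent and CuBr·SMe2 (monovalent copper), would add to the β-carbon of enone A1 anti to the C4 silyloxy group. The enolate would then be allylated at C2 trans to the new chain, giving A2 with C2, C3 and C4 in place and no ring formed.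
- In its favour: one operation would create the quaternary centre and both neighbours from the single stereocentre of A1. Chain B would arrive complete, whereas the chosen plan spends four steps on it after 16. No diazo compound, light or auxiliary is needed. On step economy for the carbon skeleton this plan is the better one.
- Against it here: the β-carbon of A1 already bears a methyl group, so the addition must build a quaternary centre beside a silyloxy carbon. The allylation has to tell methyl from homoprenyl on that quaternary carbon, a small difference, so C2 is the weak point and stays epimerisable next to the ketone. The bicycle must still be closed by methyl addition at C1 and a cation-type C1–O7 etherification through a boat, in the presence of an acid-sensitive trisubstituted alkene. The allyl group also needs rebuilding into chain A.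
- Comparison: both plans rest on one controlling element for absolute configuration and are equal there. The chosen plan sets each centre on the convex face of a rigid bicycle that already contains O7; A2 is a flexible ring. The alternative wins on length to the framework and loses on C2 control and on the late ether closure.

**Alternative 2:** The cut removes C1–O7 and C3–C4 together, so that the oxolane and the carbocycle arise in one formal [3+2] event.
- Forward key step: Sc(OTf)3 or SnCl4 would bind the lactone and ester carbonyls of cyclopropane A3. The tethered aldehyde oxygen would open the three-membered ring at the donor carbon C1 with inversion (C1–C3 broken, C1–O7 formed), and the stabilised enolate at C3 would add to the cyclic oxocarbenium carbon C4 to give A4.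
- In its favour: both rings and the bonds to three core centres would form in one step. The two substituents on C3 arrive already differentiated (endo ester for chain B, exo lactone carbonyl for the methyl group), so the facial alkylation problem of step 8 does not exist; on this point the alternative is the better plan. C2 is fixed by the cis-fused lactone, and an enantioselective intramolecular cyclopropanation could supply absolute configuration.
- Against it here: the donor carbon carries only alkyl groups, so the usual push from an aryl, vinyl or heteroatom donor is missing and proton loss to an alkene is a likely competitor. The methyl/tether arrangement at C1 must be set in A3. Afterwards the exo lactone carbonyl must be taken all the way down to CH3 at a neopentyl position, and both remaining carbons need homologation.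
- Comparison: structurally it forms the same bicycle directly where the chosen plan forms a larger one and contracts it. Mechanistically it is a polar Lewis acid process with thin precedent for an all-alkyl donor, against a photochemical rearrangement with close precedent in bicyclic diazo ketones. In step count it gains at the core and loses in functional group adjustment, so overall about equal.

**Alternative 3:** The cut is C5–C6, which opens the carbocycle to the acyclic dione A5.
- Forward key step: double kinetic deprotonation at the two acetyl methyl groups (or conversion to the bis-silyl enol ether), then one-electron oxidation with CuCl2 (divalent copper) or (NH4)2Ce(NO3)6 (tetravalent cerium), would couple the terminal carbons and give cyclohexane-1,4-dione A6.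
- In its favour: the ring-forming step is simple and cheap and leaves carbonyl groups exactly at C1 and C4, where O7 must be attached, with C3 unable to enolise. No strained intermediate and no diazo compound are handled, a practical advantage over the chosen plan.
- Against it here: the step makes no stereocentre, so the vicinal tertiary/quaternary pair C2/C3 must be built with full control in an open chain. C2 is α to a ketone in A5 and A6 and can epimerise under the basic conditions. Oligomerisation competes with ring closure. The two ketones must later be told apart (methyl addition at C1, reduction at C4 in the right sense) before the bridge can close.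
- Comparison: the chosen plan sets C1, C2 and C4 under the control of a bicycle and uses its key step only to correct the ring size. This plan has an easy key step but moves the stereochemical burden to less predictable acyclic chemistry. In length the two are comparable; in robustness of the ring-forming reaction itself the alternative is at least the equal.

Key step: step 7

Assumption: in step 3 the sulfinyl alkene is taken to add with sulfur on the carbon next to the methyl-bearing bridgehead, endo, and on the face of its s-cis conformer remote from the tolyl group; the sulfoxide used is of the handedness that leads to the bridgehead configuration of the target, and the configuration of 6 would be confirmed by crystallography before it is carried on.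

## Route

Step 1
Reactants: 1 (5-methylfuran-2-yl)methanol
Product: 2 6-hydroxy-6-methyl-2H-pyran-3(6H)-one (racemic hemiketal)
Conditions: mCPBA, CH2Cl2, 0 °C → rt
Reagents that add atoms: 3-chloroperoxybenzoic acid, OOC(=O)c1cccc(Cl)c1
Why: Achmatowicz rearrangement: oxidation of the electron-rich furan, opening to the ene-dione and reclosure through the primary hydroxyl give the pyranone hemiketal; the new centre is racemic and is erased in step 3.

Step 2
Reactants: 2 6-hydroxy-6-methyl-2H-pyran-3(6H)-one
Product: 3 6-acetoxy-6-methyl-2H-pyran-3(6H)-one (racemic)
Conditions: Ac2O, pyridine, DMAP (cat.), CH2Cl2, 0 °C → rt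
Reagents that add atoms: acetic anhydride, CC(=O)OC(C)=O
Why: Acylation of the anomeric hydroxyl with nucleophilic catalysis installs the leaving group needed to reach the pyrylium oxidation level; the enone is untouched.

Step 3
Reactants: 3 6-acetoxy-6-methyl-2H-pyran-3(6H)-one; 4 p-tolyl vinyl sulfoxide, as the enantiomer that gives the (1S,5S,6S) product
Product: 6 (1S,5S,6S)-5-methyl-6-(p-tolylsulfinyl)-8-oxabicyclo[3.2.1]oct-3-en-2-one (sulfinyl endo), via oxidopyrylium ylide 5 (not isolated)
Conditions: i-Pr2NEt, MeCN, 60 °C, slow addition of 3 to 4 (3 equiv)
Reagents that add atoms: none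
Why: Base-induced loss of acetate gives ylide 5, which undergoes a thermal [5+2] (1,3-dipolar type) cycloaddition; as with other electron-poor alkenes the substituted alkene carbon should bond to the methyl-bearing terminus in the endo mode. Attack on the s-cis sulfoxide away from the tolyl group then defines C1, C5 and C6, and since every other isomer is a diastereomer of 6 it is removed by chromatography or crystallisation.

Step 4
Reactants: 6 (1S,5S,6S)-5-methyl-6-(p-tolylsulfinyl)-8-oxabicyclo[3.2.1]oct-3-en-2-one; 7 2-(2-bromoethyl)-2-methyl-1,3-dioxolane
Product: 9 (1S,4S,5S,6S)-5-methyl-4-[2-(2-methyl-1,3-dioxolan-2-yl)ethyl]-6-(p-tolylsulfinyl)-8-oxabicyclo[3.2.1]octan-2-one (side chain exo), via Grignard reagent 8 (not isolated)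
Conditions: 7, Mg, THF, 20 °C; then slow addition to 6, CuBr·SMe2 (20 mol %), THF, −78 → −40 °C; aq. NH4Cl
Reagents that add atoms: none
Why: Copper-catalysed conjugate addition of Grignard reagent 8 (monovalent copper); the nucleophile enters C4 axially on the face syn to the oxygen bridge, away from the two-carbon bridge that carries the endo sulfinyl group, which sets chain A exo. Slow addition at low temperature keeps free Grignard reagent away from the sulfoxide and from its acidic α-hydrogen.

Step 5
Reactants: 9 (1S,4S,5S,6S)-5-methyl-4-[2-(2-methyl-1,3-dioxolan-2-yl)ethyl]-6-(p-tolylsulfinyl)-8-oxabicyclo[3.2.1]octan-2-one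
Product: 10 (1S,4S,5R)-5-methyl-4-[2-(2-methyl-1,3-dioxolan-2-yl)ethyl]-8-oxabicyclo[3.2.1]octan-2-one
Conditions: Raney Ni (W-2, deactivated in acetone), EtOH, rt
Reagents that add atoms: none
Why: Raney nickel hydrogenolysis cleaves both C–S bonds without a carbanion at C6, which would expel the β-oxygen bridge; ketone and ketal are not reduced at room temperature with deactivated catalyst.

Step 6
Reactants: 10 (1S,4S,5R)-5-methyl-4-[2-(2-methyl-1,3-dioxolan-2-yl)ethyl]-8-oxabicyclo[3.2.1]octan-2-one
Product: 12 (1S,4S,5R)-3-diazo-5-methyl-4-[2-(2-methyl-1,3-dioxolan-2-yl)ethyl]-8-oxabicyclo[3.2.1]octan-2-one, via α-trifluoroacetyl ketone 11 (not isolated)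
Conditions: LiN(SiMe3)2, THF, −78 °C; CF3CO2CH2CF3; then 4-acetamidobenzenesulfonyl azide, Et3N, H2O, MeCN, rt
Reagents that add atoms: 4-acetamidobenzenesulfonyl azide, CC(=O)Nc1ccc(cc1)S(=O)(=O)N=[N+]=[N-]
Why: Deacylative Regitz diazo transfer: the enolate can form only at C3 because C1 is a bridgehead, its trifluoroacetyl derivative 11 reacts with the sulfonyl azide, and loss of the trifluoroacetyl group gives the diazo ketone. No stereocentre is touched.

Step 7
Reactants: 12 (1S,4S,5R)-3-diazo-5-methyl-4-[2-(2-methyl-1,3-dioxolan-2-yl)ethyl]-8-oxabicyclo[3.2.1]octan-2-one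
Product: 14 methyl 1-methyl-2-exo-[2-(2-methyl-1,3-dioxolan-2-yl)ethyl]-7-oxabicyclo[2.2.1]heptane-3-endo-carboxylate (target numbering), via ketene 13 (not isolated)
Conditions: hν (365 nm LED or medium-pressure Hg lamp through Pyrex), MeOH, 0–10 °C
Reagents that add atoms: methanol, CO
Why: Photochemical Wolff rearrangement used as a ring contraction. Excitation of the diazo ketone, which the ring holds in the s-Z geometry, leads to loss of N2 concerted with a 1,2-shift of the bridgehead carbon (C4 of the target) from the carbonyl carbon to the diazo carbon, giving ketene 13; methanol adds to the ketene and the ester enol tautomerises to 14. The closest known reaction type is the light-induced contraction of cyclic and bicyclic 2-diazo ketones to strained ring-contracted esters. The six-membered carbocycle, and with it the 7-oxabicyclo[2.2.1]heptane, is closed not by a cyclisation but by this suprafacial 1,2-alkyl shift, which forms C3–C4 with retention at the migrating bridgehead. The one new stereocentre, C3, is set when the enol is protonated on the open exo face, which puts the ester endo and trans to chain A; its configuration is of no consequence because step 8 passes through the planar enolate. The step needs regioselective migration and a preference for alkyl shift over hydrogen shift from C2 or capture by a ketal oxygen: the first is secured because the bridgehead is the only group on the carbonyl carbon that can migrate, the second by direct irradiation of the conformationally fixed diazo ketone in a nucleophilic solvent without a metal catalyst. C1, C2 and C4 are not involved and keep the configuration fixed in steps 3 and 4.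

Step 8
Reactants: 14 methyl 1-methyl-2-exo-[2-(2-methyl-1,3-dioxolan-2-yl)ethyl]-7-oxabicyclo[2.2.1]heptane-3-endo-carboxylate
Product: 16 methyl 1,3-exo-dimethyl-2-exo-[2-(2-methyl-1,3-dioxolan-2-yl)ethyl]-7-oxabicyclo[2.2.1]heptane-3-endo-carboxylate (target numbering), via lithium ester enolate 15 (not isolated)
Conditions: LiN(i-Pr)2, THF, −78 °C; MeI, DMPU, −78 °C; AcOH quench at −78 °C
Reagents that add atoms: iodomethane, CI
Why: Alkylation of lithium ester enolate 15: iodomethane should approach C3 from the exo face because the endo face is screened by the C5–C6 bridge, which places the methyl group cis to chain A and leaves the ester endo. The enolate is made and quenched at −78 °C because on warming it can expel the β-oxygen bridge (E1cB).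

Step 9
Reactants: 16 methyl 1,3-exo-dimethyl-2-exo-[2-(2-methyl-1,3-dioxolan-2-yl)ethyl]-7-oxabicyclo[2.2.1]heptane-3-endo-carboxylate
Product: 17 {1,3-exo-dimethyl-2-exo-[2-(2-methyl-1,3-dioxolan-2-yl)ethyl]-7-oxabicyclo[2.2.1]heptan-3-endo-yl}methanol
Conditions: LiAlH4, Et2O, 0 °C → rt
Reagents that add atoms: none
Why: Hydride reduction of the hindered ester to the neopentyl-type primary alcohol; ketal and bridged ether are inert.

Step 10
Reactants: 17 {1,3-exo-dimethyl-2-exo-[2-(2-methyl-1,3-dioxolan-2-yl)ethyl]-7-oxabicyclo[2.2.1]heptan-3-endo-yl}methanol
Product: 18 1,3-exo-dimethyl-2-exo-[2-(2-methyl-1,3-dioxolan-2-yl)ethyl]-7-oxabicyclo[2.2.1]heptane-3-endo-carbaldehyde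
Conditions: Dess–Martin periodinane, pyridine, CH2Cl2, rt
Reagents that add atoms: none
Why: Dess–Martin oxidation under buffered conditions; the aldehyde sits on a quaternary carbon and can neither epimerise nor enolise.

Step 11
Reactants: 18 1,3-exo-dimethyl-2-exo-[2-(2-methyl-1,3-dioxolan-2-yl)ethyl]-7-oxabicyclo[2.2.1]heptane-3-endo-carbaldehyde
Product: 19 3-endo-ethenyl-1,3-exo-dimethyl-2-exo-[2-(2-methyl-1,3-dioxolan-2-yl)ethyl]-7-oxabicyclo[2.2.1]heptane
Conditions: Ph3PCH3Br, KOt-Bu, THF, 0 → 40 °C
Reagents that add atoms: methyltriphenylphosphonium bromide, C[P+](c1ccccc1)(c1ccccc1)c1ccccc1.[Br-]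
Why: Wittig methylenation of a non-enolisable aldehyde; the unstabilised methylene ylide is small enough for the neopentyl carbonyl group.

Step 12
Reactants: 19 3-endo-ethenyl-1,3-exo-dimethyl-2-exo-[2-(2-methyl-1,3-dioxolan-2-yl)ethyl]-7-oxabicyclo[2.2.1]heptane
Product: 21 1,3-exo-dimethyl-2-exo-[2-(2-methyl-1,3-dioxolan-2-yl)ethyl]-3-endo-(4-methylpent-3-enyl)-7-oxabicyclo[2.2.1]heptane, via B-alkyl-9-BBN borane 20 (not isolated)
Conditions: 9-BBN, THF, 0 → 50 °C; then Pd(dppf)Cl2 (5 mol %), Me2C=CHBr, aq. NaOH, THF, 60 °C
Reagents that add atoms: 1-bromo-2-methylprop-1-ene, CC(C)=CBr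
Why: Anti-Markovnikov hydroboration of the only alkene gives borane 20, whose primary alkyl group is transferred in a B-alkyl Suzuki–Miyaura coupling (zerovalent palladium formed in situ from Pd(dppf)Cl2) to the alkenyl bromide. This makes the C2′–C3′ bond one atom away from the neopentyl carbon, where substitution would fail, and delivers the trisubstituted alkene directly.

Step 13
Reactants: 21 1,3-exo-dimethyl-2-exo-[2-(2-methyl-1,3-dioxolan-2-yl)ethyl]-3-endo-(4-methylpent-3-enyl)-7-oxabicyclo[2.2.1]heptane
Product: 22 4-[1,3-exo-dimethyl-3-endo-(4-methylpent-3-enyl)-7-oxabicyclo[2.2.1]heptan-2-exo-yl]butan-2-one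
Conditions: PPTS, acetone/H2O, 50 °C
Reagents that add atoms: water, O
Why: Acid-catalysed ketal hydrolysis; the mild acid leaves the trisubstituted alkene and the bridged ether untouched.

Step 14
Reactants: 22 4-[1,3-exo-dimethyl-3-endo-(4-methylpent-3-enyl)-7-oxabicyclo[2.2.1]heptan-2-exo-yl]butan-2-one
Product: 23 ethyl (E)-5-[1,3-exo-dimethyl-3-endo-(4-methylpent-3-enyl)-7-oxabicyclo[2.2.1]heptan-2-exo-yl]-3-methylpent-2-enoate
Conditions: (EtO)2P(O)CH2CO2Et, NaH, THF, 0 → 50 °C
Reagents that add atoms: triethyl phosphonoacetate, CCOC(=O)CP(=O)(OCC)OCC
Why: Horner–Wadsworth–Emmons olefination of the methyl ketone; the E isomer should predominate and the Z isomer is removed by chromatography here or after step 15, because the alkene geometry decides the carbinol configuration in step 16.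

Step 15
Reactants: 23 ethyl (E)-5-[1,3-exo-dimethyl-3-endo-(4-methylpent-3-enyl)-7-oxabicyclo[2.2.1]heptan-2-exo-yl]-3-methylpent-2-enoate
Product: 24 (E)-5-[1,3-exo-dimethyl-3-endo-(4-methylpent-3-enyl)-7-oxabicyclo[2.2.1]heptan-2-exo-yl]-3-methylpent-2-en-1-ol
Conditions: i-Bu2AlH, CH2Cl2, −78 → 0 °C
Reagents that add atoms: none
Why: 1,2-Reduction of the conjugated ester by i-Bu2AlH gives the E allylic alcohol without touching the isolated alkene.

Step 16
Reactants: 24 (E)-5-[1,3-exo-dimethyl-3-endo-(4-methylpent-3-enyl)-7-oxabicyclo[2.2.1]heptan-2-exo-yl]-3-methylpent-2-en-1-ol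
Product: 25 (2S,3S)-2,3-epoxy alcohol of 24
Conditions: Ti(Oi-Pr)4 (10 mol %), L-(+)-diethyl tartrate (12 mol %), t-BuOOH, 4 Å MS, CH2Cl2, −20 °C
Reagents that add atoms: tert-butyl hydroperoxide, CC(C)(C)OO
Why: Sharpless asymmetric epoxidation: the titanium tartrate catalyst (tetravalent titanium) delivers oxygen only to the allylic alcohol, and L-(+)-diethyl tartrate selects the face that gives the (2S,3S) epoxide, the same pairing as for geraniol. Control is by the ligand, so the distant stereocentres do not interfere.

Step 17
Reactants: 25 (2S,3S)-2,3-epoxy alcohol of 24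
Product: 27 (S)-5-[1,3-exo-dimethyl-3-endo-(4-methylpent-3-enyl)-7-oxabicyclo[2.2.1]heptan-2-exo-yl]-3-methylpent-1-en-3-ol, via epoxy iodide 26 (not isolated)
Conditions: PPh3, I2, imidazole, Et2O/MeCN, 0 °C; then Zn, EtOH, reflux
Reagents that add atoms: none
Why: Appel-type iodination of the primary alcohol, then zinc insertion into the C–I bond and β-elimination, opens the epoxide to the tertiary allylic alcohol. The C–O bond at the carbinol carbon is never broken, so the configuration set in step 16 is kept.

Step 18
Reactants: 27 (S)-5-[1,3-exo-dimethyl-3-endo-(4-methylpent-3-enyl)-7-oxabicyclo[2.2.1]heptan-2-exo-yl]-3-methylpent-1-en-3-ol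
Product: 28 triethylsilyl ether of 27
Conditions: Et3SiOTf, 2,6-lutidine, CH2Cl2, −78 °C
Reagents that add atoms: triethylsilyl trifluoromethanesulfonate, CC[Si](CC)(CC)OS(=O)(=O)C(F)(F)F
Why: Silylation with the reactive triflate protects the hindered tertiary allylic alcohol, which would otherwise be ionised or chlorinated in steps 20 and 21.

Step 19
Reactants: 28 triethylsilyl ether of 27
Product: 29 (R)-epoxide of 28 at the chain B alkene
Conditions: D-fructose-derived Shi ketone (30 mol %), Oxone (2KHSO5·KHSO4·K2SO4), K2CO3, Bu4NHSO4, MeCN/CH2(OMe)2/aq. Na2B4O7 buffer, 0 °C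
Reagents that add atoms: potassium peroxymonosulfate, [K+].[O-]S(=O)(=O)OO
Why: Shi epoxidation: the chiral dioxirane attacks the electron-rich trisubstituted alkene and not the monosubstituted vinyl group. With the D-fructose-derived ketone the spiro transition state should give the (R) configuration at the CH carbon, by analogy with trans-disubstituted and other trisubstituted alkenes.

Step 20
Reactants: 29 (R)-epoxide of 28 at the chain B alkene
Product: 30 bromohydrin with tertiary bromide next to the (R) secondary alcohol
Conditions: MgBr2·OEt2, Et2O, −40 → 0 °C
Reagents that add atoms: magnesium bromide diethyl etherate, Br[Mg]Br.CCOCC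
Why: Lewis acid assisted opening of the trisubstituted epoxide by bromide at the tertiary carbon (borderline SN2, Markovnikov sense) gives the tertiary bromide and leaves the C–O stereocentre untouched; low temperature suppresses Meinwald rearrangement. Any regioisomeric bromohydrin would ionise to the same bromonium ion in step 21 and is therefore no stereochemical liability.

Step 21
Reactants: 30 bromohydrin with tertiary bromide next to the (R) secondary alcohol
Product: 33 triethylsilyl ether of the target, via chlorosulfite ester 31 (not isolated), via bromonium chloride ion pair 32 (not isolated)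
Conditions: SOCl2, pyridine, CH2Cl2, −20 °C → rt
Reagents that add atoms: thionyl chloride, O=S(Cl)Cl
Why: Chlorodehydroxylation with neighbouring-group participation: chlorosulfite 31 ionises with backside attack of the vicinal bromine, giving bromonium ion 32 with inversion at the former carbinol carbon, and chloride opens 32 at the tertiary carbon. The result is the (S) secondary bromide next to the tertiary chloride; direct substitution at the neopentyl-type carbinol carbon is too slow to compete, and the endo chain cannot be reached by O7.

Step 22
Reactants: 33 triethylsilyl ether of the target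
Product: 34 target
Conditions: HF·pyridine, pyridine, THF, 0 °C → rt
Reagents that add atoms: none
Why: Fluoride-driven cleavage of the silyl ether under buffered, non-basic conditions; the bromochloride and the tertiary allylic alcohol survive.

## Compound list

1 | (5-methylfuran-2-yl)methanol (5-methylfurfuryl alcohol) | Cc1ccc(CO)o1 | starting material
2 | 6-hydroxy-6-methyl-2H-pyran-3(6H)-one (racemic hemiketal) | CC1(O)C=CC(=O)CO1 | intermediate
3 | 6-acetoxy-6-methyl-2H-pyran-3(6H)-one (racemic) | CC(=O)OC1(C)C=CC(=O)CO1 | intermediate
4 | p-tolyl vinyl sulfoxide (one enantiomer; configuration at sulfur not encoded in the SMILES of 4, 6 and 9) | C=CS(=O)c1ccc(C)cc1 | starting material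
5 | 6-methylpyrylium-3-olate (oxidopyrylium ylide, not isolated) | Cc1ccc([O-])c[o+]1 | intermediate
6 | (1S,5S,6S)-5-methyl-6-(p-tolylsulfinyl)-8-oxabicyclo[3.2.1]oct-3-en-2-one (sulfinyl endo, on the carbon next to the methyl-bearing bridgehead) | C1=CC(=O)[C@@H]2C[C@H](S(=O)c3ccc(C)cc3)[C@@]1(C)O2 | intermediate
7 | 2-(2-bromoethyl)-2-methyl-1,3-dioxolane | CC1(CCBr)OCCO1 | starting material
8 | [2-(2-methyl-1,3-dioxolan-2-yl)ethyl]magnesium bromide (not isolated) | CC1(CC[Mg]Br)OCCO1 | intermediate
9 | (1S,4S,5S,6S)-5-methyl-4-[2-(2-methyl-1,3-dioxolan-2-yl)ethyl]-6-(p-tolylsulfinyl)-8-oxabicyclo[3.2.1]octan-2-one (side chain exo, sulfinyl endo) | CC3(OCCO3)CC[C@H]1CC(=O)[C@@H]2C[C@H](S(=O)c4ccc(C)cc4)[C@@]1(C)O2 | intermediate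
10 | (1S,4S,5R)-5-methyl-4-[2-(2-methyl-1,3-dioxolan-2-yl)ethyl]-8-oxabicyclo[3.2.1]octan-2-one (side chain exo) | CC3(OCCO3)CC[C@H]1CC(=O)[C@@H]2CC[C@@]1(C)O2 | intermediate
11 | 3-(trifluoroacetyl) derivative of 10 (enolised β-diketone, not isolated) | CC3(OCCO3)CC[C@H]1C(C(=O)C(F)(F)F)C(=O)[C@@H]2CC[C@@]1(C)O2 | intermediate
12 | (1S,4S,5R)-3-diazo-5-methyl-4-[2-(2-methyl-1,3-dioxolan-2-yl)ethyl]-8-oxabicyclo[3.2.1]octan-2-one (side chain exo) | CC3(OCCO3)CC[C@H]1C(=[N+]=[N-])C(=O)[C@@H]2CC[C@@]1(C)O2 | intermediate
13 | 1-methyl-2-exo-[2-(2-methyl-1,3-dioxolan-2-yl)ethyl]-3-(oxomethylidene)-7-oxabicyclo[2.2.1]heptane (ketene, target numbering, not isolated) | CC3(OCCO3)CC[C@H]1C(=C=O)[C@@H]2CC[C@@]1(C)O2 | intermediate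
14 | methyl 1-methyl-2-exo-[2-(2-methyl-1,3-dioxolan-2-yl)ethyl]-7-oxabicyclo[2.2.1]heptane-3-endo-carboxylate (target numbering) | CC3(OCCO3)CC[C@H]1[C@H](C(=O)OC)[C@@H]2CC[C@@]1(C)O2 | intermediate
15 | lithium enolate of 14 (not isolated) | CC3(OCCO3)CC[C@H]1C(=C([O-])OC)[C@@H]2CC[C@@]1(C)O2.[Li+] | intermediate
16 | methyl 1,3-exo-dimethyl-2-exo-[2-(2-methyl-1,3-dioxolan-2-yl)ethyl]-7-oxabicyclo[2.2.1]heptane-3-endo-carboxylate | CC3(OCCO3)CC[C@H]1[C@](C)(C(=O)OC)[C@@H]2CC[C@@]1(C)O2 | intermediate
17 | {1,3-exo-dimethyl-2-exo-[2-(2-methyl-1,3-dioxolan-2-yl)ethyl]-7-oxabicyclo[2.2.1]heptan-3-endo-yl}methanol | CC3(OCCO3)CC[C@H]1[C@](C)(CO)[C@@H]2CC[C@@]1(C)O2 | intermediate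
18 | 1,3-exo-dimethyl-2-exo-[2-(2-methyl-1,3-dioxolan-2-yl)ethyl]-7-oxabicyclo[2.2.1]heptane-3-endo-carbaldehyde | CC3(OCCO3)CC[C@H]1[C@](C)(C=O)[C@@H]2CC[C@@]1(C)O2 | intermediate
19 | 3-endo-ethenyl-1,3-exo-dimethyl-2-exo-[2-(2-methyl-1,3-dioxolan-2-yl)ethyl]-7-oxabicyclo[2.2.1]heptane | CC3(OCCO3)CC[C@H]1[C@](C)(C=C)[C@@H]2CC[C@@]1(C)O2 | intermediate
20 | 9-{2-[3-endo-yl of 19]ethyl}-9-borabicyclo[3.3.1]nonane (hydroboration product of 19, not isolated) | CC3(OCCO3)CC[C@H]1[C@](C)(CCB4C5CCCC4CCC5)[C@@H]2CC[C@@]1(C)O2 | intermediate
21 | 1,3-exo-dimethyl-2-exo-[2-(2-methyl-1,3-dioxolan-2-yl)ethyl]-3-endo-(4-methylpent-3-enyl)-7-oxabicyclo[2.2.1]heptane | CC3(OCCO3)CC[C@H]1[C@](C)(CCC=C(C)C)[C@@H]2CC[C@@]1(C)O2 | intermediate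
22 | 4-[1,3-exo-dimethyl-3-endo-(4-methylpent-3-enyl)-7-oxabicyclo[2.2.1]heptan-2-exo-yl]butan-2-one | CC(=O)CC[C@H]1[C@](C)(CCC=C(C)C)[C@@H]2CC[C@@]1(C)O2 | intermediate
23 | ethyl (E)-5-[1,3-exo-dimethyl-3-endo-(4-methylpent-3-enyl)-7-oxabicyclo[2.2.1]heptan-2-exo-yl]-3-methylpent-2-enoate | CCOC(=O)/C=C(\C)CC[C@H]1[C@](C)(CCC=C(C)C)[C@@H]2CC[C@@]1(C)O2 | intermediate
24 | (E)-5-[1,3-exo-dimethyl-3-endo-(4-methylpent-3-enyl)-7-oxabicyclo[2.2.1]heptan-2-exo-yl]-3-methylpent-2-en-1-ol | OC/C=C(\C)CC[C@H]1[C@](C)(CCC=C(C)C)[C@@H]2CC[C@@]1(C)O2 | intermediate
25 | [(2S,3S)-3-methyl-3-{2-[bicyclic unit of 24]ethyl}oxiran-2-yl]methanol | OC[C@@H]1O[C@@]1(C)CC[C@H]2[C@](C)(CCC=C(C)C)[C@@H]3CC[C@@]2(C)O3 | intermediate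
26 | primary iodide of 25 (same spatial arrangement, not isolated) | IC[C@@H]1O[C@@]1(C)CC[C@H]2[C@](C)(CCC=C(C)C)[C@@H]3CC[C@@]2(C)O3 | intermediate
27 | (S)-5-[1,3-exo-dimethyl-3-endo-(4-methylpent-3-enyl)-7-oxabicyclo[2.2.1]heptan-2-exo-yl]-3-methylpent-1-en-3-ol | C=C[C@@](C)(O)CC[C@H]1[C@](C)(CCC=C(C)C)[C@@H]2CC[C@@]1(C)O2 | intermediate
28 | triethylsilyl ether of 27 | C=C[C@@](C)(O[Si](CC)(CC)CC)CC[C@H]1[C@](C)(CCC=C(C)C)[C@@H]2CC[C@@]1(C)O2 | intermediate
29 | epoxide of 28 at the chain B alkene, (R) at the CH carbon | C=C[C@@](C)(O[Si](CC)(CC)CC)CC[C@H]1[C@](C)(CC[C@H]3OC3(C)C)[C@@H]2CC[C@@]1(C)O2 | intermediate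
30 | bromohydrin of 29: tertiary bromide, (R) secondary alcohol | C=C[C@@](C)(O[Si](CC)(CC)CC)CC[C@H]1[C@](C)(CC[C@@H](O)C(C)(C)Br)[C@@H]2CC[C@@]1(C)O2 | intermediate
31 | chlorosulfite ester of 30 (not isolated) | C=C[C@@](C)(O[Si](CC)(CC)CC)CC[C@H]1[C@](C)(CC[C@@H](OS(Cl)=O)C(C)(C)Br)[C@@H]2CC[C@@]1(C)O2 | intermediate
32 | bromonium ion from 31, chloride counter-ion (not isolated) | C=C[C@@](C)(O[Si](CC)(CC)CC)CC[C@H]1[C@](C)(CC[C@@H]3[Br+]C3(C)C)[C@@H]2CC[C@@]1(C)O2.[Cl-] | intermediate
33 | triethylsilyl ether of the target, (S) secondary bromide and tertiary chloride in chain B | C=C[C@@](C)(O[Si](CC)(CC)CC)CC[C@H]1[C@](C)(CC[C@H](Br)C(C)(C)Cl)[C@@H]2CC[C@@]1(C)O2 | intermediate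
34 | target | C=C[C@@](C)(O)CC[C@H]1[C@](C)(CC[C@H](Br)C(C)(C)Cl)[C@@H]2CC[C@@]1(C)O2 | target

## Step count and least certain steps

Total: 22 steps. Longest linear sequence: 22 steps (1 to 34); 4 and 7 are bought and enter in steps 3 and 4.

**Step 7 (key step).** What may go wrong: a hydrogen shift from C2, or capture of the carbene-like intermediate by a ketal oxygen, may compete with the shift of the bridgehead, because the contraction builds strain into the bicycle. Material would then be lost to a conjugated enone instead of being contracted. Fallback, from 10 back to 14: a quasi-Favorskii (semibenzilic) contraction. Ketone 10 would be brominated at C3 (LiN(SiMe3)2, then N-bromosuccinimide, −78 °C) to the α-bromo ketone F1, whose equatorial C–Br bond is antiperiplanar to the bond between the carbonyl carbon and the bridgehead. NaOMe in MeOH would then add to the carbonyl group and the bridgehead carbon would shift to C3 with loss of bromide; this path is enforced because the bridgehead α′ position cannot enolise. The product is 14, in which the C3 configuration is again immaterial.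

**Step 3.** What may go wrong: dimerisation of the ylide may outrun cycloaddition to a weakly activated alkene, and facial discrimination by the sulfinyl group may be too small to give a separable major isomer. Fallback, from 3 back to 10: the cycloaddition would be run with methyl acrylate, a much better partner for oxidopyrylium ylides, to give the racemic endo ester F2. Saponification (LiOH) and resolution of the racemic acid through its crystalline salt with (R)- or (S)-1-phenylethylamine would give acid F3. Barton decarboxylation through the N-hydroxypyridine-2-thione ester F4 (t-BuSH, hν) would remove the carboxyl group by a radical path, which does not open the oxygen bridge, and give enone F5. Conjugate addition of 8 to F5 under the conditions of step 4 would then give 10 directly, so step 5 is no longer needed.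

**Step 8.** What may go wrong: opening of the oxygen bridge by β-elimination from the ester enolate, and an exo preference eroded by the exo chain on C2. Fallback, from 14 back to 18: an enolate-free methylation through a cyclopropane. Ester 14 would be reduced (LiAlH4) to the alcohol F6 and oxidised (Dess–Martin periodinane) to the aldehyde F7. F7 would be converted under soft enolisation (t-BuMe2SiOTf, Et3N) into the silyl enol ether F8, which is neutral and cannot eliminate. Simmons–Smith cyclopropanation (Et2Zn, CH2I2) would deliver the methylene group to the exo face and give the siloxycyclopropane F9. Fluoride (Bu4NF, then protic work-up) would open the cyclopropanolate at the less substituted carbon, turning the new CH2 into the exo methyl group and regenerating the endo aldehyde, that is 18.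

**Step 21 (with step 20).** What may go wrong: proton loss from the bromonium ion to an allylic bromide, rearrangement during epoxide opening, or ionisation at the protected allylic oxygen of chain A under the acidic by-products. Fallback, from 28 back to 33: direct bromochlorination of the trisubstituted alkene of 28 with tetrabutylammonium dichlorobromate (Bu4N+ BrCl2−, CH2Cl2, −78 °C). This adds bromine and chlorine anti and in the Markovnikov sense but without facial control, so 33 would be formed together with its epimer at the bromine-bearing carbon, F10, and the two would be separated by preparative HPLC. Stereocontrol is given up in exchange for a two-step shorter and milder endgame.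

## Further compounds

F1 | step 7 | 3-bromo-5-methyl-4-exo-[2-(2-methyl-1,3-dioxolan-2-yl)ethyl]-8-oxabicyclo[3.2.1]octan-2-one (either epimer at C3) | CC3(OCCO3)CC[C@H]1C(Br)C(=O)[C@@H]2CC[C@@]1(C)O2
F2 | step 3 | methyl 5-methyl-2-oxo-8-oxabicyclo[3.2.1]oct-3-ene-6-endo-carboxylate (racemate; the enantiomer needed is drawn) | C1=CC(=O)[C@@H]2C[C@H](C(=O)OC)[C@@]1(C)O2
F3 | step 3 | 5-methyl-2-oxo-8-oxabicyclo[3.2.1]oct-3-ene-6-endo-carboxylic acid (resolved, bridgeheads as in 6) | C1=CC(=O)[C@@H]2C[C@H](C(=O)O)[C@@]1(C)O2
F4 | step 3 | 2-thioxopyridin-1(2H)-yl ester of F3 | C1=CC(=O)[C@@H]2C[C@H](C(=O)ON3C=CC=CC3=S)[C@@]1(C)O2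
F5 | step 3 | (1S,5R)-5-methyl-8-oxabicyclo[3.2.1]oct-3-en-2-one | C1=CC(=O)[C@@H]2CC[C@@]1(C)O2
F6 | step 8 | {1-methyl-2-exo-[2-(2-methyl-1,3-dioxolan-2-yl)ethyl]-7-oxabicyclo[2.2.1]heptan-3-endo-yl}methanol | CC3(OCCO3)CC[C@H]1[C@H](CO)[C@@H]2CC[C@@]1(C)O2
F7 | step 8 | 1-methyl-2-exo-[2-(2-methyl-1,3-dioxolan-2-yl)ethyl]-7-oxabicyclo[2.2.1]heptane-3-carbaldehyde (endo drawn; C3 may epimerise) | CC3(OCCO3)CC[C@H]1[C@H](C=O)[C@@H]2CC[C@@]1(C)O2
F8 | step 8 | tert-butyldimethylsilyl enol ether of F7 (exocyclic C3=CH–OSi, either geometry) | CC3(OCCO3)CC[C@H]1C(=CO[Si](C)(C)C(C)(C)C)[C@@H]2CC[C@@]1(C)O2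
F9 | step 8 | spiro siloxycyclopropane from F8 (cyclopropane CH2 exo on C3, carbinol carbon endo) | CC3(OCCO3)CC[C@H]1[C@@]4(CC4O[Si](C)(C)C(C)(C)C)[C@@H]2CC[C@@]1(C)O2
F10 | step 21 | epimer of 33 at the bromine-bearing carbon, (R) bromide | C=C[C@@](C)(O[Si](CC)(CC)CC)CC[C@H]1[C@](C)(CC[C@@H](Br)C(C)(C)Cl)[C@@H]2CC[C@@]1(C)O2
A1 | alternative 1 | (S)-4-(tert-butyldimethylsilyloxy)-3-methylcyclohex-2-en-1-one | CC1=CC(=O)CC[C@@H]1O[Si](C)(C)C(C)(C)C
A2 | alternative 1 | 2-allyl-4-(tert-butyldimethylsilyloxy)-3-methyl-3-(4-methylpent-3-enyl)cyclohexanone (C2, C3, C4 as in the target) | C=CC[C@H]1[C@](C)(CCC=C(C)C)[C@@H](O[Si](C)(C)C(C)(C)C)CCC1=O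
A3 | alternative 2 | methyl 6-methyl-2-oxo-6-(3-oxopropyl)-3-oxabicyclo[3.1.0]hexane-1-carboxylate (donor–acceptor cyclopropane lactone) | O=C3OC[C@H]1[C@]3(C(=O)OC)[C@@]1(C)CCC=O
A4 | alternative 2 | lactone-fused 7-oxabicyclo[2.2.1]heptane (ester endo and lactone carbonyl exo on C3, lactone CH2 exo on C2) | O=C3OC[C@H]1[C@]3(C(=O)OC)[C@@H]2CC[C@@]1(C)O2
A5 | alternative 3 | 3-methyl-4-[2-(2-methyl-1,3-dioxolan-2-yl)ethyl]-3-[2-(triisopropylsilyloxy)ethyl]hexane-2,5-dione | CC3(OCCO3)CC[C@H](C(C)=O)[C@](C)(CCO[Si](C(C)C)(C(C)C)C(C)C)C(C)=O
A6 | alternative 3 | 3-methyl-2-[2-(2-methyl-1,3-dioxolan-2-yl)ethyl]-3-[2-(triisopropylsilyloxy)ethyl]cyclohexane-1,4-dione | CC3(OCCO3)CC[C@H]1[C@](C)(CCO[Si](C(C)C)(C(C)C)C(C)C)C(=O)CCC1=O
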